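## Structural features

The target is a 2-aryl-3-methoxychroman-4-one, that is a 3-O-methyl dihydroflavonol. Ring A is a benzene ring with methoxy groups at C5, C6 and C7; ring C is the fused dihydropyranone (O1, C2, C3, C4, C4a, C8a); ring B, a 3,5-dihydroxy-4-methoxyphenyl group, sits on C2. The only stereocentres are the neighbouring carbons C2 and C3, both R, which places the aryl group and the C3 methoxy group trans on ring C. C3 is alpha to the C4 ketone and C2 carries the ring oxygen O1 beta to it, so base can enolise C3 and expel the O1 phenoxide; this ring opening and reclosure would erase both centres and makes the finished ketone the most fragile part of the molecule. The two free phenols of ring B are oxidation-prone and must stay masked to the end, and no deprotection may touch the four aryl methyl ethers or the alkyl methyl ether at C3. The real difficulty is to set C2 and C3 as one enantiomer with the C3 oxygen already methylated, because methylating a free 3-hydroxy ketone would need the very conditions ring C does not tolerate. The key step uses the fact that O1–C2(aryl)–C3(OMe)–C4 is a 1-aryl-2-methoxybut-3-en-1-ol in disguise: the carbinol carbon is C2, the methoxy-bearing carbon is C3, and the internal vinyl carbon is the latent C4, which later bonds to C4a of ring A and is oxidised to the ketone. Because C2 ends up as an aryl ether, its oxygen can be exchanged with inversion, so the readily made syn alcohol leads to the trans ring.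

## Logic of the disconnections

18 to 17. The two phenolic O–H groups of ring B are traced back to O–CH2Ph bonds. Benzyl ethers survive hydride, oxidants, the redox condensation and palladium, and come off under neutral conditions. The gain is an intermediate with no acidic or oxidisable group. The forward step must cleave two aryl benzyl ethers without reducing C4=O or the benzylic C2–O1 bond and without base.

17 to 15. The C4=O bond is traced back to an exocyclic C4=CH2 bond. An exocyclic alkene is what a ring-forming carbopalladation leaves behind, and it cannot enolise, so C3 stays safe until the ketone appears. The forward step must be an oxidative cleavage that spares two electron-rich arenes and the benzyl ethers and is run buffered.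

15 to 14. The C4–C4a bond is cut, leaving iodine on C4a and a vinyl group whose internal carbon is C4. This opens ring C to an acyclic aryl ether. The forward closure must be 6-exo and not 7-endo, and the new double bond must not migrate into the ring, which would flatten C3.

14 to 11 and 13. The O1–C2 bond is cut. This separates ring A from the stereodefined C2–C3 unit and gives a phenol and a secondary alcohol, the natural partners of a redox condensation. The forward step must invert the carbinol carbon completely, so 11 has to be the syn (1S,2S) isomer. Followed descriptor by descriptor, (1S,2S) in 11 becomes (1R,2S) in 14; after that nothing changes in space, and only the priority rules turn this into (2R,3S) in 15 and (2R,3R) in 17 and 18. No structural correction is needed.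

11 to 4 and 9. The bond between the carbinol carbon and the methoxy-bearing carbon (C2–C3 of the chromanone) is cut. It is the only C–C bond between the two stereocentres, and the cut gives an aldehyde and a three-carbon allylboron nucleophile that already carries the O-methyl group and the latent C4. Both stereocentres, the C3 ether and the handle for ring closure then arise in one step from achiral pieces. The forward step must control syn versus anti (through the Z geometry of 9) and the aldehyde face (through a chiral acid).

9 to 5 and 6. The C–B bond is cut. Allylic deprotonation of 5 gives an oxygen-chelated allyl anion of fixed cis geometry, and 6 supplies the pinacol boron unit. The forward step must borylate at the carbon remote from oxygen and keep the Z geometry through work-up.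

13 to 12. The C–I bond ortho to the hydroxyl is cut. Both ortho positions of 12 are equivalent and the para position is blocked, so there is no regiochemical question. The forward step must stop at mono-iodination and must not oxidise the electron-rich phenol.

4 to 3 to 2 to 1. The formyl group is traced back through the benzylic alcohol to the methyl ester, and the benzyl ethers to the free phenols. The forward steps need only routine chemoselectivity.

## Other disconnections considered

Alternative 1: The cut is through O1–C8a and C4–C4a at once. The anti hydroxy ester A1 would be combined with the aryne A3, released by CsF from the silyl triflate A2; the alkoxide oxygen adds to the aryne and the aryl anion then attacks the ester, giving A4, which is the same compound as 17. In its favour, both ring bonds form in one operation, the C4 oxidation state arrives with the ester so no carbon is excised, C2 is carried through with retention so no inversion step is needed, and the regiochemistry is matched, since the nucleophile should add to the aryne carbon remote from the flanking methoxy group. Against it, the alkoxide of A1 is a beta-alkoxide of an alpha-methoxy ester, open to retro-aldol cleavage back to 4 and to epimerisation at the alpha carbon. A secondary aliphatic alkoxide is a poorer aryne partner than a phenoxide, and the aryl anion may be quenched by a hydroxyl proton before it reaches the ester. A4 would also be formed in the presence of basic fluoride, the conditions under which ring C opens. In addition, A2 needs several steps and A1 needs an anti-selective asymmetric glycolate aldol, which is less general than the syn version. Compared with the chosen plan, it is better in atom economy and, on paper, equal or better in step count. It is weaker mechanistically, because it stacks three uncertain events in a basic medium on a base-labile substrate, whereas the chosen plan makes the same two ring bonds in two separately understood steps under neutral conditions.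

Alternative 2: The cut is the C3–O bond. The enantioenriched flavanone A5 would be converted by Et3N and Me3SiOTf into the silyl enol ether A6, and dimethyldioxirane would oxidise it on the face opposite the C2 aryl group (Rubottom oxidation) to give the trans hydroxy ketone A7. In its favour, the diastereocontrol rests on the C2 substituent alone and is as dependable as the chair transition state of the chosen key step. The skeleton comes from classical flavanone chemistry, no carbon is wasted and no inversion is needed. Against it, the absolute configuration must be secured earlier by a separate asymmetric synthesis of A5, and A5 can racemise by retro-oxa-Michael opening under the amine base of the enolisation. The larger problem is that A7 is a free alpha-hydroxy ketone that still has to be O-methylated: basic methylation invites ring opening, epimerisation and dehydrogenation to the flavonol, and non-basic methylation of this hindered secondary alcohol is uncertain. Compared with the chosen plan, it is equal in step count and diastereocontrol and better in atom economy. It is worse structurally, because the chosen plan brings the C3 methyl ether in with 9 and never exposes a 3-hydroxy ketone.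

Alternative 3: The cuts are the C3–O and C4–O bonds. OsO4 with N-methylmorpholine N-oxide would dihydroxylate the C3=C4 bond of the 2H-chromene A8 opposite the C2 aryl group to give the 2,3-trans-3,4-cis diol A9. In its favour, this is one of the most dependable alkene oxidations, it runs under neutral conditions, and its facial selectivity is substrate-controlled and needs no chiral catalyst; on that point it is equal or better than the chosen key step. Against it, A8 needs its own asymmetric synthesis and its stereocentre is labile, because 2H-chromenes open and reclose by a reversible electrocyclic process. After the key step the two cis hydroxyls must be told apart. Oxidising the benzylic C4 hydroxyl first leads to A7 and the methylation problem of Alternative 2; methylating C3 first has no clear bias. C4 also arrives at the alcohol level and needs an extra oxidation. Compared with the chosen plan, it has about as many operations after the key step (oxidation, methylation, debenzylation against four), but more before it, and it handles the fragile C3 centre in more functional-group steps.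

Key step: step 5

Assumption: (R)-TRIP is taken to direct addition to the Re face of 4, as it does in the parent allylboration of aryl aldehydes; if the opposite sense is found, (S)-TRIP is used and nothing else changes.

## Route

Step 1
Reactants: 1 methyl 3,5-dihydroxy-4-methoxybenzoate
Product: 2 methyl 3,5-bis(benzyloxy)-4-methoxybenzoate
Conditions: BnBr (2.3 equiv), K2CO3, DMF, 60 °C
Reagents that add atoms: benzyl bromide, BrCc1ccccc1
Why: Williamson ether synthesis; both phenoxides are alkylated by the reactive benzylic bromide while the methyl ester is inert to carbonate in DMF.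

Step 2
Reactants: 2 methyl 3,5-bis(benzyloxy)-4-methoxybenzoate
Product: 3 [3,5-bis(benzyloxy)-4-methoxyphenyl]methanol
Conditions: LiAlH4, THF, 0 °C; aq. NaOH work-up
Reagents that add atoms: none
Why: Hydride reduction of an aryl ester to the primary alcohol; aryl benzyl and methyl ethers are untouched.

Step 3
Reactants: 3 [3,5-bis(benzyloxy)-4-methoxyphenyl]methanol
Product: 4 3,5-bis(benzyloxy)-4-methoxybenzaldehyde
Conditions: MnO2 (activated, excess), CH2Cl2, rt
Reagents that add atoms: none
Why: MnO2 oxidises benzylic alcohols selectively and stops at the aldehyde; the reagent is removed by filtration.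

Step 4
Reactants: 5 allyl methyl ether; 6 2-isopropoxy-4,4,5,5-tetramethyl-1,3,2-dioxaborolane
Product: 9 (Z)-2-(3-methoxyallyl)-4,4,5,5-tetramethyl-1,3,2-dioxaborolane, via (Z)-3-methoxyallyllithium 7 (not isolated), via lithium isopropoxyborate complex 8 (not isolated)
Conditions: s-BuLi, THF, −78 °C; then 6, −78 °C; then HCl (1.0 equiv, Et2O), −78 °C → rt; distillation
Reagents that add atoms: none
Why: Allylic deprotonation next to oxygen gives an allyl anion held cis by O–Li chelation, and the boron electrophile is attacked at the carbon remote from oxygen to give the ate complex 8. One equivalent of anhydrous acid removes the isopropoxide without hydrolysing the enol ether, so the Z geometry is kept (lithiation–borylation).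

Step 5
Reactants: 4 3,5-bis(benzyloxy)-4-methoxybenzaldehyde; 9 (Z)-2-(3-methoxyallyl)-4,4,5,5-tetramethyl-1,3,2-dioxaborolane
Product: 11 (1S,2S)-1-[3,5-bis(benzyloxy)-4-methoxyphenyl]-2-methoxybut-3-en-1-ol, via pinacol borate ester 10 (not isolated)
Conditions: (R)-TRIP [(R)-3,3'-bis(2,4,6-triisopropylphenyl)-1,1'-binaphthyl-2,2'-diyl hydrogen phosphate] (5 mol%), 4 Å MS, toluene, −45 °C; then aq. NaHCO3
Reagents that add atoms: none
Why: The acidic P–OH hydrogen-bonds to a boronate oxygen of 9 while the phosphoryl oxygen contacts the formyl C–H of 4, and the allyl unit is transferred through a closed six-membered chair (Zimmerman–Traxler type) in which the B–O and C–C bonds form together with allylic transposition. The closest known reaction type is the chiral phosphoric acid-catalysed allyl-, crotyl- and gamma-alkoxyallylboration of aldehydes with pinacol boronates. No ring is closed; the one skeletal bond formed is the later C2–C3 bond of the chromanone. Relative configuration: the aryl group of 4 sits equatorial and the Z-methoxy group is forced axial in the chair, which turns Z geometry into the syn relation. Absolute configuration: the 2,4,6-triisopropylphenyl groups of the (R) acid should leave only the Re face of the bound aldehyde open, which gives 1S and with it 2S. The step needs enantio-, diastereo- and gamma-regioselectivity; these rest on the geometric purity of distilled 9, on the low temperature that suppresses the slow uncatalysed racemic pathway, and on the absence of ortho substituents or competing Lewis-basic sites near the formyl group of 4. The borate ester 10 is hydrolysed on aqueous work-up, and the dry, weakly acidic medium leaves the enol ether of 9 and the benzyl ethers intact.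

Step 6
Reactants: 12 3,4,5-trimethoxyphenol
Product: 13 2-iodo-3,4,5-trimethoxyphenol
Conditions: NIS (1.0 equiv), CH2Cl2, −20 → 0 °C, dark
Reagents that add atoms: N-iodosuccinimide, O=C1CCC(=O)N1I
Why: Electrophilic aromatic iodination; the two ortho positions are equivalent and the para position is blocked, and one equivalent of a mild iodonium source at low temperature limits di-iodination and oxidation of the phenol.

Step 7
Reactants: 11 (1S,2S)-1-[3,5-bis(benzyloxy)-4-methoxyphenyl]-2-methoxybut-3-en-1-ol; 13 2-iodo-3,4,5-trimethoxyphenol
Product: 14 1,3-bis(benzyloxy)-5-[(1R,2S)-1-(2-iodo-3,4,5-trimethoxyphenoxy)-2-methoxybut-3-en-1-yl]-2-methoxybenzene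
Conditions: PPh3, DIAD, toluene, 0 °C → rt
Reagents that add atoms: none
Why: Mitsunobu reaction; the phenoxide of 13, made more acidic by the ortho iodine, displaces the alkoxyphosphonium group by SN2 with inversion at the carbinol carbon (1S to 1R). Ionisation should be disfavoured by the two meta alkoxy groups, the twisted para methoxy group, the adjacent electron-withdrawing methoxy carbon and the non-polar solvent.

Step 8
Reactants: 14 1,3-bis(benzyloxy)-5-[(1R,2S)-1-(2-iodo-3,4,5-trimethoxyphenoxy)-2-methoxybut-3-en-1-yl]-2-methoxybenzene
Product: 15 (2R,3S)-2-[3,5-bis(benzyloxy)-4-methoxyphenyl]-3,5,6,7-tetramethoxy-4-methylidenechromane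
Conditions: Pd(OAc)2 (10 mol%), PPh3 (20 mol%), Ag2CO3, MeCN, 80 °C
Reagents that add atoms: none
Why: Intramolecular Mizoroki–Heck reaction; zerovalent palladium formed in situ inserts into the C–I bond, the aryl group adds 6-exo-trig to the internal vinyl carbon, and beta-hydride elimination of the C4 hydrogen gives the exocyclic alkene. Ag2CO3 removes iodide and suppresses re-addition of the palladium hydride that would move the double bond into the ring; C2 and C3 are not touched.

Step 9
Reactants: 15 (2R,3S)-2-[3,5-bis(benzyloxy)-4-methoxyphenyl]-3,5,6,7-tetramethoxy-4-methylidenechromane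
Product: 17 (2R,3R)-2-[3,5-bis(benzyloxy)-4-methoxyphenyl]-3,5,6,7-tetramethoxychroman-4-one, via vicinal diol 16 (not isolated)
Conditions: OsO4 (cat.), NaIO4, 2,6-lutidine, dioxane/H2O 3:1, rt
Reagents that add atoms: OsO4, O=[Os](=O)(=O)=O (oxygen carrier); NaIO4, [Na+].[O-]I(=O)(=O)=O (stoichiometric oxygen source)
Why: Lemieux–Johnson oxidation; osmylation of the 1,1-disubstituted alkene and periodate cleavage of the diol give the ketone and formaldehyde. Unlike ozone, OsO4 does not attack the electron-rich arenes, and the lutidine buffer keeps the medium too mild to enolise C3.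

Step 10
Reactants: 17 (2R,3R)-2-[3,5-bis(benzyloxy)-4-methoxyphenyl]-3,5,6,7-tetramethoxychroman-4-one
Product: 18 (2R,3R)-2-(3,5-dihydroxy-4-methoxyphenyl)-3,5,6,7-tetramethoxychroman-4-one
Conditions: H2 (1 atm), Pd/C (10 wt%), EtOAc, rt
Reagents that add atoms: none
Why: Catalytic hydrogenolysis of the two aryl benzyl ethers under neutral conditions, which avoids enolisation and ring opening. Aryl benzyl ethers should cleave faster than the cyclic benzylic C2–O1 bond or the electron-rich aryl ketone is reduced, so the reaction is stopped at full debenzylation.

## Compound list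

1 | methyl 3,5-dihydroxy-4-methoxybenzoate | COC(=O)c1cc(O)c(OC)c(O)c1 | starting material
2 | methyl 3,5-bis(benzyloxy)-4-methoxybenzoate | COC(=O)c1cc(OCc2ccccc2)c(OC)c(OCc2ccccc2)c1 | intermediate
3 | [3,5-bis(benzyloxy)-4-methoxyphenyl]methanol | OCc1cc(OCc2ccccc2)c(OC)c(OCc2ccccc2)c1 | intermediate
4 | 3,5-bis(benzyloxy)-4-methoxybenzaldehyde | O=Cc1cc(OCc2ccccc2)c(OC)c(OCc2ccccc2)c1 | intermediate
5 | allyl methyl ether (3-methoxyprop-1-ene) | C=CCOC | starting material
6 | 2-isopropoxy-4,4,5,5-tetramethyl-1,3,2-dioxaborolane | CC(C)OB1OC(C)(C)C(C)(C)O1 | starting material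
7 | (Z)-3-methoxyallyllithium | CO/C=C\C[Li] | intermediate (not isolated)
8 | lithium isopropoxy[(Z)-3-methoxyallyl](pinacolato)borate | [Li+].CO/C=C\C[B-]1(OC(C)C)OC(C)(C)C(C)(C)O1 | intermediate (not isolated)
9 | (Z)-2-(3-methoxyallyl)-4,4,5,5-tetramethyl-1,3,2-dioxaborolane | CO/C=C\CB1OC(C)(C)C(C)(C)O1 | intermediate
10 | 2-{[(1S,2S)-1-[3,5-bis(benzyloxy)-4-methoxyphenyl]-2-methoxybut-3-en-1-yl]oxy}-4,4,5,5-tetramethyl-1,3,2-dioxaborolane | C=C[C@H](OC)[C@H](c1cc(OCc2ccccc2)c(OC)c(OCc2ccccc2)c1)OB1OC(C)(C)C(C)(C)O1 | intermediate (not isolated)
11 | (1S,2S)-1-[3,5-bis(benzyloxy)-4-methoxyphenyl]-2-methoxybut-3-en-1-ol | C=C[C@H](OC)[C@H](c1cc(OCc2ccccc2)c(OC)c(OCc2ccccc2)c1)O | intermediate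
12 | 3,4,5-trimethoxyphenol | COc1cc(O)cc(OC)c1OC | starting material
13 | 2-iodo-3,4,5-trimethoxyphenol | COc1cc(O)c(I)c(OC)c1OC | intermediate
14 | 1,3-bis(benzyloxy)-5-[(1R,2S)-1-(2-iodo-3,4,5-trimethoxyphenoxy)-2-methoxybut-3-en-1-yl]-2-methoxybenzene | C=C[C@H](OC)[C@@H](c1cc(OCc2ccccc2)c(OC)c(OCc2ccccc2)c1)Oc1cc(OC)c(OC)c(OC)c1I | intermediate
15 | (2R,3S)-2-[3,5-bis(benzyloxy)-4-methoxyphenyl]-3,5,6,7-tetramethoxy-4-methylidenechromane | COc1cc2c(c(OC)c1OC)C(=C)[C@H](OC)[C@@H](c1cc(OCc3ccccc3)c(OC)c(OCc3ccccc3)c1)O2 | intermediate
16 | (2R,3R)-2-[3,5-bis(benzyloxy)-4-methoxyphenyl]-4-(hydroxymethyl)-3,5,6,7-tetramethoxychroman-4-ol (configuration at C4 not assigned) | COc1cc2c(c(OC)c1OC)C(O)(CO)[C@H](OC)[C@@H](c1cc(OCc3ccccc3)c(OC)c(OCc3ccccc3)c1)O2 | intermediate (not isolated)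
17 | (2R,3R)-2-[3,5-bis(benzyloxy)-4-methoxyphenyl]-3,5,6,7-tetramethoxychroman-4-one | COc1cc2c(c(OC)c1OC)C(=O)[C@H](OC)[C@@H](c1cc(OCc3ccccc3)c(OC)c(OCc3ccccc3)c1)O2 | intermediate
18 | (2R,3R)-2-(3,5-dihydroxy-4-methoxyphenyl)-3,5,6,7-tetramethoxychroman-4-one | COc1cc2c(c(OC)c1OC)C(=O)[C@H](OC)[C@@H](c1cc(O)c(OC)c(O)c1)O2 | target

## Step count and least certain steps

Total step count: 10. Longest linear sequence: 8 steps (steps 1, 2, 3, 5, 7, 8, 9, 10); steps 4 and 6 prepare the two side fragments.

Step 5 (key step). The most likely failure is insufficient facial discrimination, or the opposite sense of induction, with this electron-rich aldehyde and a functionalised boronate. A second risk is erosion of the syn selectivity if the uncatalysed pathway competes or if 9 is not geometrically pure. The fallback replaces catalyst control by reagent control. It sets out from 4 and uses 7, generated from 5 as in step 4. Addition of 7 to (+)-Ipc2BOMe (Ipc = isopinocampheyl; the B-methoxyborane prepared from (−)-α-pinene) at −78 °C should give the lithium methoxyborate F1. BF3·OEt2 then removes the methoxide to leave the allylborane F2, 4 is added at −78 °C to give the borinate F3, and NaOH/H2O2 releases 11, where the route is rejoined. This enantiomer of the reagent is chosen because the parent allyl reagent of the same series attacks the Re face of aryl aldehydes.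

Step 7. The most likely failure is partial ionisation of the benzylic alkoxyphosphonium intermediate, which would cost stereochemical fidelity at the carbinol carbon. The other risk is slow capture by the hindered, weakly acidic phenol, which would let elimination compete. The fallback separates the inversion from the C–O bond formation. From 11, a Mitsunobu reaction with 4-nitrobenzoic acid, a much stronger and smaller acid than 13, should give the inverted ester (1R,2S)-1-[3,5-bis(benzyloxy)-4-methoxyphenyl]-2-methoxybut-3-en-1-yl 4-nitrobenzoate F4. K2CO3 in methanol then frees the anti alcohol (1R,2S)-1-[3,5-bis(benzyloxy)-4-methoxyphenyl]-2-methoxybut-3-en-1-ol F5. An Ullmann-type etherification (CuI, 3,4,7,8-tetramethyl-1,10-phenanthroline, Cs2CO3, toluene, 100 °C) joins F5 to 2-bromo-1-iodo-3,4,5-trimethoxybenzene F6, itself made from 5-iodo-1,2,3-trimethoxybenzene and N-bromosuccinimide. The coupling occurs at the C–I bond and leaves the carbinol C–O bond, and so its configuration, untouched, giving the bromo analogue of 14, 1,3-bis(benzyloxy)-5-[(1R,2S)-1-(2-bromo-3,4,5-trimethoxyphenoxy)-2-methoxybut-3-en-1-yl]-2-methoxybenzene F7. The Heck cyclisation of step 8 applied to F7, with P(t-Bu)3 in place of PPh3, returns to the route at 15.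

Step 8. The most likely failure is migration of the new exocyclic double bond into ring C through re-addition of the palladium hydride, which would destroy the C3 centre. Competing 7-endo closure and reductive loss of iodine from the hindered, electron-rich aryl iodide are also possible. The fallback replaces carbopalladation by a polar addition. From 14, Lemieux–Johnson cleavage of the vinyl group (OsO4 cat., NaIO4, 2,6-lutidine), by way of the diol (3S,4R)-4-[3,5-bis(benzyloxy)-4-methoxyphenyl]-4-(2-iodo-3,4,5-trimethoxyphenoxy)-3-methoxybutane-1,2-diol F8, should give the aldehyde (2R,3R)-3-[3,5-bis(benzyloxy)-4-methoxyphenyl]-3-(2-iodo-3,4,5-trimethoxyphenoxy)-2-methoxypropanal F9. An intramolecular Nozaki–Hiyama–Kishi reaction (CrCl2, NiCl2 cat., DMF, rt) adds the arylchromium species to the aldehyde under non-basic conditions and closes ring C as (2R,3S)-2-[3,5-bis(benzyloxy)-4-methoxyphenyl]-3,5,6,7-tetramethoxychroman-4-ol F10. Dess–Martin periodinane oxidises F10 to 17, where the route is rejoined; steps 8 and 9 are bypassed.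

Step 9. The most likely failure is slow osmylation of the 1,1-disubstituted alkene, which is flanked by the C5 and C3 methoxy groups. A long reaction time would then expose the product ketone to epimerisation or ring opening. The fallback engages the alkene with a small electrophilic oxidant. From 15, dimethyldioxirane in acetone at 0 °C should give the spiro-epoxide (2R,3R)-2-[3,5-bis(benzyloxy)-4-methoxyphenyl]-3,5,6,7-tetramethoxyspiro[chromane-4,2'-oxirane] F11. Periodic acid (H5IO6) in wet THF opens F11 to 16 and cleaves it in the same flask, returning to the route at 17.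

## Further compounds

F1 | step 5 | lithium methoxy[(Z)-3-methoxyallyl]bis(isopinocampheyl)borate, Ipc groups from (−)-α-pinene (not isolated) | [Li+].CO/C=C\C[B-](OC)([C@H]1C[C@H]2C[C@@H]([C@@H]1C)C2(C)C)[C@H]1C[C@H]2C[C@@H]([C@@H]1C)C2(C)C
F2 | step 5 | [(Z)-3-methoxyallyl]bis(isopinocampheyl)borane, Ipc groups from (−)-α-pinene (not isolated) | CO/C=C\CB([C@H]1C[C@H]2C[C@@H]([C@@H]1C)C2(C)C)[C@H]1C[C@H]2C[C@@H]([C@@H]1C)C2(C)C
F3 | step 5 | (1S,2S)-1-[3,5-bis(benzyloxy)-4-methoxyphenyl]-2-methoxybut-3-en-1-yl bis(isopinocampheyl)borinate (not isolated) | C=C[C@H](OC)[C@H](c1cc(OCc2ccccc2)c(OC)c(OCc2ccccc2)c1)OB([C@H]1C[C@H]2C[C@@H]([C@@H]1C)C2(C)C)[C@H]1C[C@H]2C[C@@H]([C@@H]1C)C2(C)C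
F4 | step 7 | (1R,2S)-1-[3,5-bis(benzyloxy)-4-methoxyphenyl]-2-methoxybut-3-en-1-yl 4-nitrobenzoate | C=C[C@H](OC)[C@@H](c1cc(OCc2ccccc2)c(OC)c(OCc2ccccc2)c1)OC(=O)c1ccc(cc1)[N+](=O)[O-]
F5 | step 7 | (1R,2S)-1-[3,5-bis(benzyloxy)-4-methoxyphenyl]-2-methoxybut-3-en-1-ol | C=C[C@H](OC)[C@@H](c1cc(OCc2ccccc2)c(OC)c(OCc2ccccc2)c1)O
F6 | step 7 | 2-bromo-1-iodo-3,4,5-trimethoxybenzene | COc1cc(I)c(Br)c(OC)c1OC
F7 | step 7 | 1,3-bis(benzyloxy)-5-[(1R,2S)-1-(2-bromo-3,4,5-trimethoxyphenoxy)-2-methoxybut-3-en-1-yl]-2-methoxybenzene | C=C[C@H](OC)[C@@H](c1cc(OCc2ccccc2)c(OC)c(OCc2ccccc2)c1)Oc1cc(OC)c(OC)c(OC)c1Br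
F8 | step 8 | (3S,4R)-4-[3,5-bis(benzyloxy)-4-methoxyphenyl]-4-(2-iodo-3,4,5-trimethoxyphenoxy)-3-methoxybutane-1,2-diol (C2 epimers, not isolated) | OCC(O)[C@H](OC)[C@@H](c1cc(OCc2ccccc2)c(OC)c(OCc2ccccc2)c1)Oc1cc(OC)c(OC)c(OC)c1I
F9 | step 8 | (2R,3R)-3-[3,5-bis(benzyloxy)-4-methoxyphenyl]-3-(2-iodo-3,4,5-trimethoxyphenoxy)-2-methoxypropanal | O=C[C@H](OC)[C@@H](c1cc(OCc2ccccc2)c(OC)c(OCc2ccccc2)c1)Oc1cc(OC)c(OC)c(OC)c1I
F10 | step 8 | (2R,3S)-2-[3,5-bis(benzyloxy)-4-methoxyphenyl]-3,5,6,7-tetramethoxychroman-4-ol (C4 epimers) | COc1cc2c(c(OC)c1OC)C(O)[C@H](OC)[C@@H](c1cc(OCc3ccccc3)c(OC)c(OCc3ccccc3)c1)O2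
F11 | step 9 | (2R,3R)-2-[3,5-bis(benzyloxy)-4-methoxyphenyl]-3,5,6,7-tetramethoxyspiro[chromane-4,2'-oxirane] (C4 epimers) | COc1cc2c(c(OC)c1OC)C1(CO1)[C@H](OC)[C@@H](c1cc(OCc3ccccc3)c(OC)c(OCc3ccccc3)c1)O2
A1 | alternative 1 | methyl (2R,3R)-3-[3,5-bis(benzyloxy)-4-methoxyphenyl]-3-hydroxy-2-methoxypropanoate | COC(=O)[C@H](OC)[C@@H](c1cc(OCc2ccccc2)c(OC)c(OCc2ccccc2)c1)O
A2 | alternative 1 | 3,4,5-trimethoxy-2-(trimethylsilyl)phenyl trifluoromethanesulfonate | COc1cc(OS(=O)(=O)C(F)(F)F)c([Si](C)(C)C)c(OC)c1OC
A3 | alternative 1 | 3,4,5-trimethoxybenzyne (1,2-didehydro-3,4,5-trimethoxybenzene) | COC1=C(OC)C(OC)=CC#C1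
A4 | alternative 1 | (2R,3R)-2-[3,5-bis(benzyloxy)-4-methoxyphenyl]-3,5,6,7-tetramethoxychroman-4-one (identical with 17) | COc1cc2c(c(OC)c1OC)C(=O)[C@H](OC)[C@@H](c1cc(OCc3ccccc3)c(OC)c(OCc3ccccc3)c1)O2
A5 | alternative 2 | (2S)-2-[3,5-bis(benzyloxy)-4-methoxyphenyl]-5,6,7-trimethoxychroman-4-one | COc1cc2c(c(OC)c1OC)C(=O)C[C@@H](c1cc(OCc3ccccc3)c(OC)c(OCc3ccccc3)c1)O2
A6 | alternative 2 | (2S)-2-[3,5-bis(benzyloxy)-4-methoxyphenyl]-5,6,7-trimethoxy-4-(trimethylsilyloxy)-2H-chromene | COc1cc2c(c(OC)c1OC)C(O[Si](C)(C)C)=C[C@@H](c1cc(OCc3ccccc3)c(OC)c(OCc3ccccc3)c1)O2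
A7 | alternative 2 | (2R,3R)-2-[3,5-bis(benzyloxy)-4-methoxyphenyl]-3-hydroxy-5,6,7-trimethoxychroman-4-one | COc1cc2c(c(OC)c1OC)C(=O)[C@H](O)[C@@H](c1cc(OCc3ccccc3)c(OC)c(OCc3ccccc3)c1)O2
A8 | alternative 3 | (2S)-2-[3,5-bis(benzyloxy)-4-methoxyphenyl]-5,6,7-trimethoxy-2H-chromene | COc1cc2c(c(OC)c1OC)C=C[C@@H](c1cc(OCc3ccccc3)c(OC)c(OCc3ccccc3)c1)O2
A9 | alternative 3 | (2R,3S,4S)-2-[3,5-bis(benzyloxy)-4-methoxyphenyl]-5,6,7-trimethoxychromane-3,4-diol | COc1cc2c(c(OC)c1OC)[C@H](O)[C@H](O)[C@@H](c1cc(OCc3ccccc3)c(OC)c(OCc3ccccc3)c1)O2
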